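**Retrosynthetic overview**

- Agehoustin E is 5-hydroxy-6,7,8,2',4',5'-hexamethoxyflavone; the last step is methanolysis of a 2,4,5-trimethoxybenzoate ester on the C5 oxygen.
- Ring C, the only ring built, is disconnected at C2=C3, the double bond between C2 (which carries ring B) and C3 (alpha to the C4 ketone), by an intramolecular ylide–ester Wittig olefination.
- The strategy rests on C5 and C8a of ring A, the two carbons flanking C4a, both bearing oxygen: the precursor is a mirror-symmetric 2,6-bis(aroyloxy)phenacylidene triphenylphosphorane, and either ester carbonyl closes to the same flavone.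
- The ylide comes from 2,6-dihydroxy-3,4,5-trimethoxyacetophenone by alpha-bromination, PPh3 and double O-aroylation; the acetophenone comes from 2,3,4-trimethoxybenzaldehyde by bromination, methoxylation, Dakin oxidation, C-acetylation and ketone-directed demethylation.

Key step: step 10

Remark: the boron chelates that the ortho-hydroxy ketones form with BF3 and BCl3 in steps 4 and 5 are hydrolysed in the aqueous work-up of the same step and are treated as part of that work-up, not as separate compounds.

**Route**

Step 1
Reactants: 1 2,3,4-trimethoxybenzaldehyde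
Product: 2 5-bromo-2,3,4-trimethoxybenzaldehyde
Conditions: NBS, MeCN, rt → 50 °C
Reagents that add atoms: N-bromosuccinimide, O=C1CCC(=O)N1Br
Why: Electrophilic aromatic bromination should go to C5, which is para to the C2 methoxy, ortho to the C4 methoxy and meta to the formyl group, whereas C6 is ortho to the aldehyde and activated only by the twisted C3 methoxy.

Step 2
Reactants: 2 5-bromo-2,3,4-trimethoxybenzaldehyde
Product: 3 2,3,4,5-tetramethoxybenzaldehyde
Conditions: NaOMe, CuBr (cat.), EtOAc (cat.), MeOH–DMF, reflux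
Reagents that add atoms: sodium methoxide, [Na+].[O-]C
Why: Ullmann-type methoxylation of the aryl bromide under catalysis by monovalent copper should exchange bromide for methoxide, and the non-enolisable aldehyde tolerates methoxide.

Step 3
Reactants: 3 2,3,4,5-tetramethoxybenzaldehyde
Product: 5 2,3,4,5-tetramethoxyphenol, via tetramethoxyphenyl formate 4 (not isolated)
Conditions: 30% aq. H2O2, H2SO4 (cat.), MeOH, rt
Reagents that add atoms: hydrogen peroxide, OO
Why: In this acid-catalysed Dakin (Baeyer–Villiger-type) oxidation the aryl group, made electron-rich by its ortho and para methoxy groups, migrates in preference to hydride, and the resulting formate is methanolysed in the same flask.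

Step 4
Reactants: 5 2,3,4,5-tetramethoxyphenol
Product: 6 1-(2-hydroxy-3,4,5,6-tetramethoxyphenyl)ethanone
Conditions: AcOH, BF3·OEt2, 85 °C; aq. NaOAc work-up
Reagents that add atoms: acetic acid, CC(=O)O
Why: BF3-mediated Friedel–Crafts (Fries-type) C-acetylation can only take the single free ring position, ortho to the hydroxyl, and the product is held as its boron chelate until work-up, which protects it from further reaction.

Step 5
Reactants: 6 1-(2-hydroxy-3,4,5,6-tetramethoxyphenyl)ethanone
Product: 7 1-(2,6-dihydroxy-3,4,5-trimethoxyphenyl)ethanone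
Conditions: BCl3 (3 equiv), CH2Cl2, −20 °C → rt; aq. HCl work-up
Reagents that add atoms: none
Why: In this ketone-directed Lewis-acid ether cleavage BCl3 bridges the carbonyl oxygen and the C6 methoxy oxygen in a six-membered chelate and chloride removes that methyl group, while the three methoxy groups remote from the carbonyl should react more slowly at low temperature.

Step 6
Reactants: 7 1-(2,6-dihydroxy-3,4,5-trimethoxyphenyl)ethanone
Product: 8 2-bromo-1-(2,6-dihydroxy-3,4,5-trimethoxyphenyl)ethanone
Conditions: CuBr2 (2.1 equiv), EtOAc–CHCl3, reflux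
Reagents that add atoms: CuBr2 (divalent copper bromide), [Cu+2].[Br-].[Br-]
Why: Heterogeneous alpha-bromination of the methyl ketone by CuBr2 through its enol should be clean because ring A is hexasubstituted and cannot be brominated, and no base is present to close the hydroxy bromoketone to a benzofuranone.

Step 7
Reactants: 8 2-bromo-1-(2,6-dihydroxy-3,4,5-trimethoxyphenyl)ethanone; 9 triphenylphosphine
Product: 10 [2-(2,6-dihydroxy-3,4,5-trimethoxyphenyl)-2-oxoethyl]triphenylphosphonium bromide
Conditions: MeCN, rt
Reagents that add atoms: none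
Why: SN2 quaternisation of PPh3 by the primary phenacyl bromide is fast under neutral conditions, in which the phenols stay un-ionised and cannot displace bromide themselves.

Step 8
Reactants: 11 2,4,5-trimethoxybenzoic acid
Product: 12 2,4,5-trimethoxybenzoyl chloride
Conditions: (COCl)2, DMF (cat.), CH2Cl2, 0 °C → rt
Reagents that add atoms: oxalyl chloride, O=C(Cl)C(=O)Cl
Why: Standard acid chloride formation through the DMF-derived chloroiminium catalyst, used crude after evaporation.

Step 9
Reactants: 10 [2-(2,6-dihydroxy-3,4,5-trimethoxyphenyl)-2-oxoethyl]triphenylphosphonium bromide; 12 2,4,5-trimethoxybenzoyl chloride (2.5 equiv)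
Product: 15 4,5,6-trimethoxy-2-[(triphenyl-λ5-phosphanylidene)acetyl]-1,3-phenylene bis(2,4,5-trimethoxybenzoate), via dihydroxy ylide 13 (not isolated), via monoester ylide 14 (not isolated)
Conditions: Et3N (4 equiv), DMAP (cat.), CH2Cl2, 0 °C → rt
Reagents that add atoms: none
Why: Et3N first deprotonates the acidic phosphonium methylene to the keto-stabilised ylide, and DMAP-catalysed O-acylation then esterifies both phenols, since acid chlorides attack keto ylides at best reversibly at the enolate oxygen and the acyl groups should end on the phenoxides.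

Step 10
Reactants: 15 4,5,6-trimethoxy-2-[(triphenyl-λ5-phosphanylidene)acetyl]-1,3-phenylene bis(2,4,5-trimethoxybenzoate)
Product: 16 6,7,8-trimethoxy-4-oxo-2-(2,4,5-trimethoxyphenyl)-4H-chromen-5-yl 2,4,5-trimethoxybenzoate
Conditions: toluene (0.01 M), reflux, N2
Reagents that add atoms: none
Why: On heating, the keto-stabilised ylide carbon adds to the carbonyl of one ortho 2,4,5-trimethoxybenzoate to give a betaine that closes to a 1,2-oxaphosphetane, and cycloreversion expels Ph3PO and leaves the C2=C3 double bond, so ring C arises by olefination and not by condensation and dehydration. This is the intramolecular Wittig reaction of ortho-acyloxyphenacylidene phosphoranes on ester carbonyls, the known route from such ylides to chromones and flavones. Ring C closes in a 6-exo-trig mode, the ylide carbon attacking an ester C=O that lies outside the forming six-membered ring (C3, C4, C4a, C8a, O1, C2). No stereocenter is formed and the new double bond is endocyclic, so no geometric isomers arise. The selectivity needed is between the two ester carbonyls and between cyclisation and bimolecular acyl transfer: the two esters are exchanged by the mirror plane through C1 and C4 of the ring A precursor, so either closure gives the same flavone 16, and the six-membered closure at high dilution should outpace intermolecular reactions. The medium is neutral and aprotic, so the methyl ethers and the second aryl ester should survive.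

Step 11
Reactants: 16 6,7,8-trimethoxy-4-oxo-2-(2,4,5-trimethoxyphenyl)-4H-chromen-5-yl 2,4,5-trimethoxybenzoate
Product: 17 Agehoustin E (5-hydroxy-6,7,8-trimethoxy-2-(2,4,5-trimethoxyphenyl)-4H-chromen-4-one)
Conditions: K2CO3 (0.5 equiv), MeOH–THF, rt
Reagents that add atoms: none
Why: Base-catalysed transesterification with methanol should cleave the aryl ester readily because the C5 phenoxide next to the C4 carbonyl is a good leaving group, while the methyl ethers and the pyranone are inert at room temperature.

**Compound list**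

1 | 2,3,4-trimethoxybenzaldehyde | O=Cc1ccc(OC)c(OC)c1OC | starting material
2 | 5-bromo-2,3,4-trimethoxybenzaldehyde | O=Cc1cc(Br)c(OC)c(OC)c1OC | intermediate
3 | 2,3,4,5-tetramethoxybenzaldehyde | O=Cc1cc(OC)c(OC)c(OC)c1OC | intermediate
4 | 2,3,4,5-tetramethoxyphenyl formate | O=COc1cc(OC)c(OC)c(OC)c1OC | intermediate
5 | 2,3,4,5-tetramethoxyphenol | Oc1cc(OC)c(OC)c(OC)c1OC | intermediate
6 | 1-(2-hydroxy-3,4,5,6-tetramethoxyphenyl)ethanone | CC(=O)c1c(O)c(OC)c(OC)c(OC)c1OC | intermediate
7 | 1-(2,6-dihydroxy-3,4,5-trimethoxyphenyl)ethanone | CC(=O)c1c(O)c(OC)c(OC)c(OC)c1O | intermediate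
8 | 2-bromo-1-(2,6-dihydroxy-3,4,5-trimethoxyphenyl)ethanone | O=C(CBr)c1c(O)c(OC)c(OC)c(OC)c1O | intermediate
9 | triphenylphosphine | c1ccc(P(c2ccccc2)c2ccccc2)cc1 | starting material
10 | [2-(2,6-dihydroxy-3,4,5-trimethoxyphenyl)-2-oxoethyl]triphenylphosphonium bromide | O=C(C[P+](c1ccccc1)(c1ccccc1)c1ccccc1)c1c(O)c(OC)c(OC)c(OC)c1O.[Br-] | intermediate
11 | 2,4,5-trimethoxybenzoic acid | O=C(O)c1cc(OC)c(OC)cc1OC | starting material
12 | 2,4,5-trimethoxybenzoyl chloride | O=C(Cl)c1cc(OC)c(OC)cc1OC | intermediate
13 | 1-(2,6-dihydroxy-3,4,5-trimethoxyphenyl)-2-(triphenyl-λ5-phosphanylidene)ethanone | O=C(C=P(c1ccccc1)(c1ccccc1)c1ccccc1)c1c(O)c(OC)c(OC)c(OC)c1O | intermediate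
14 | 3-hydroxy-4,5,6-trimethoxy-2-[(triphenyl-λ5-phosphanylidene)acetyl]phenyl 2,4,5-trimethoxybenzoate | COc1cc(OC)c(C(=O)Oc2c(OC)c(OC)c(OC)c(O)c2C(=O)C=P(c3ccccc3)(c4ccccc4)c5ccccc5)cc1OC | intermediate
15 | 4,5,6-trimethoxy-2-[(triphenyl-λ5-phosphanylidene)acetyl]-1,3-phenylene bis(2,4,5-trimethoxybenzoate) | COc1cc(OC)c(C(=O)Oc2c(OC)c(OC)c(OC)c(OC(=O)c3cc(OC)c(OC)cc3OC)c2C(=O)C=P(c4ccccc4)(c5ccccc5)c6ccccc6)cc1OC | intermediate
16 | 6,7,8-trimethoxy-4-oxo-2-(2,4,5-trimethoxyphenyl)-4H-chromen-5-yl 2,4,5-trimethoxybenzoate | COc1cc(OC)c(-c2cc(=O)c3c(OC(=O)c4cc(OC)c(OC)cc4OC)c(OC)c(OC)c(OC)c3o2)cc1OC | intermediate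
17 | Agehoustin E, 5-hydroxy-6,7,8-trimethoxy-2-(2,4,5-trimethoxyphenyl)-4H-chromen-4-one | COc1cc(OC)c(-c2cc(=O)c3c(O)c(OC)c(OC)c(OC)c3o2)cc1OC | target

**Step count**

Total steps: 11. Longest linear sequence: 10 steps (steps 1–7 and 9–11, from 1); step 8 is a one-step side branch from 11.

**Steps most likely to fail**

Step 10. The betaine formed when the ylide adds to the hindered, electron-rich ester carbonyl may collapse by loss of the phenoxide (aroyl migration from oxygen to carbon, giving a doubly stabilised and unreactive ylide) instead of closing to the oxaphosphetane, or the addition may be too slow. The fallback uses the phosphorus handle intermolecularly and sets out from 10. Treatment of 10 with aqueous K2CO3 in CH2Cl2 frees ylide 13. Wittig olefination of 13 with commercial 2,4,5-trimethoxybenzaldehyde in refluxing toluene should give (E)-1-(2,6-dihydroxy-3,4,5-trimethoxyphenyl)-3-(2,4,5-trimethoxyphenyl)prop-2-en-1-one F1. Oxidative cyclisation of F1 with catalytic I2 in DMSO at 120 °C closes ring C through either of the two equivalent hydroxyls. The route is rejoined at 17.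

Step 9. Acylation may stay incomplete or go astray, since the two phenols are hydrogen-bonded to the ketone and sterically flanked, and irreversible acylation at the ylide carbon may compete. The fallback installs the esters before phosphorus, sets out from 7 and uses 12. Aroylation of 7 with 12 in pyridine with DMAP should give 2-acetyl-4,5,6-trimethoxy-1,3-phenylene bis(2,4,5-trimethoxybenzoate) F2. Alpha-bromination with phenyltrimethylammonium tribromide in THF, chosen to spare the electron-rich aroyl rings, should give 2-(bromoacetyl)-4,5,6-trimethoxy-1,3-phenylene bis(2,4,5-trimethoxybenzoate) F3. PPh3 in MeCN then gives [2-(2,6-bis(2,4,5-trimethoxybenzoyloxy)-3,4,5-trimethoxyphenyl)-2-oxoethyl]triphenylphosphonium bromide F4, and a wash with aqueous Na2CO3 liberates the ylide. The route is rejoined at 15.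

Step 5. Regiocontrol of the ether cleavage may be lost: once the existing phenol has formed its boron chelate with the ketone, cleavage of the C6 methyl ether may be slow, and other methyl ethers of the contiguous array may be cleaved in competition. The fallback carries the C6 methyl ether through to the flavone and sets out from 6.

- CuBr2 in EtOAc–CHCl3 should give 2-bromo-1-(2-hydroxy-3,4,5,6-tetramethoxyphenyl)ethanone F5.
- PPh3 gives [2-(2-hydroxy-3,4,5,6-tetramethoxyphenyl)-2-oxoethyl]triphenylphosphonium bromide F6.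
- Aqueous Na2CO3 frees 1-(2-hydroxy-3,4,5,6-tetramethoxyphenyl)-2-(triphenyl-λ5-phosphanylidene)ethanone F7.
- A single O-aroylation with 12 (Et3N, DMAP) gives 3,4,5,6-tetramethoxy-2-[(triphenyl-λ5-phosphanylidene)acetyl]phenyl 2,4,5-trimethoxybenzoate F8.
- Refluxing toluene effects the same intramolecular Wittig closure to 5,6,7,8-tetramethoxy-2-(2,4,5-trimethoxyphenyl)-4H-chromen-4-one F9.
- BCl3 (1.1 equiv, CH2Cl2, −78 → 0 °C) removes only the C5 methyl group of F9, which sits next to the C4 carbonyl, a selectivity well established for polymethoxyflavones.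

The route is rejoined at 17.

**Further compounds**

F1 | step 10 | (E)-1-(2,6-dihydroxy-3,4,5-trimethoxyphenyl)-3-(2,4,5-trimethoxyphenyl)prop-2-en-1-one | O=C(/C=C/c1cc(OC)c(OC)cc1OC)c1c(O)c(OC)c(OC)c(OC)c1O
F2 | step 9 | 2-acetyl-4,5,6-trimethoxy-1,3-phenylene bis(2,4,5-trimethoxybenzoate) | CC(=O)c1c(OC(=O)c2cc(OC)c(OC)cc2OC)c(OC)c(OC)c(OC)c1OC(=O)c1cc(OC)c(OC)cc1OC
F3 | step 9 | 2-(bromoacetyl)-4,5,6-trimethoxy-1,3-phenylene bis(2,4,5-trimethoxybenzoate) | O=C(CBr)c1c(OC(=O)c2cc(OC)c(OC)cc2OC)c(OC)c(OC)c(OC)c1OC(=O)c1cc(OC)c(OC)cc1OC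
F4 | step 9 | [2-(2,6-bis(2,4,5-trimethoxybenzoyloxy)-3,4,5-trimethoxyphenyl)-2-oxoethyl]triphenylphosphonium bromide | O=C(C[P+](c1ccccc1)(c1ccccc1)c1ccccc1)c1c(OC(=O)c2cc(OC)c(OC)cc2OC)c(OC)c(OC)c(OC)c1OC(=O)c1cc(OC)c(OC)cc1OC.[Br-]
F5 | step 5 | 2-bromo-1-(2-hydroxy-3,4,5,6-tetramethoxyphenyl)ethanone | O=C(CBr)c1c(O)c(OC)c(OC)c(OC)c1OC
F6 | step 5 | [2-(2-hydroxy-3,4,5,6-tetramethoxyphenyl)-2-oxoethyl]triphenylphosphonium bromide | O=C(C[P+](c1ccccc1)(c1ccccc1)c1ccccc1)c1c(O)c(OC)c(OC)c(OC)c1OC.[Br-]
F7 | step 5 | 1-(2-hydroxy-3,4,5,6-tetramethoxyphenyl)-2-(triphenyl-λ5-phosphanylidene)ethanone | O=C(C=P(c1ccccc1)(c1ccccc1)c1ccccc1)c1c(O)c(OC)c(OC)c(OC)c1OC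
F8 | step 5 | 3,4,5,6-tetramethoxy-2-[(triphenyl-λ5-phosphanylidene)acetyl]phenyl 2,4,5-trimethoxybenzoate | COc1cc(OC)c(C(=O)Oc2c(OC)c(OC)c(OC)c(OC)c2C(=O)C=P(c3ccccc3)(c4ccccc4)c5ccccc5)cc1OC
F9 | step 5 | 5,6,7,8-tetramethoxy-2-(2,4,5-trimethoxyphenyl)-4H-chromen-4-one | COc1cc(OC)c(-c2cc(=O)c3c(OC)c(OC)c(OC)c(OC)c3o2)cc1OC
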